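The γ-lactone (O1, C2=O, C3, C4, C5) is opened at the O1–C2 bond and C5 is raised to an aldehyde. In this open form C4–H, lying between the formyl carbon C5 and the fully substituted carbinol C3, is the only epimerisable centre. An alcohol dehydrogenase reduces one C4 epimer while the other equilibrates, and the new C5–OH closes the ring onto the C2 ester: one operation sets C4, forms O1–C2 and delivers the target with its phenols free. The precursor is the (2S)-α-hydroxy-β-formyl methyl ester, epimeric at the formyl carbon, made by a proline-catalysed aldol of dihydroconiferyl aldehyde with methyl syringylpyruvate.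

Key step: step 5

Remarks and assumptions
- The target is (3S,4R). In the open-chain precursor the carbinol is 2S (same spatial arrangement as lactone C3). The formyl-bearing carbon that leads to 4R is 3S in the aldehyde and is named 3R in the hydroxy ester only because the CIP priorities change.
- Assumption for the aldol: the ester arm of the keto ester is taken to occupy the site normally held by the aldehyde substituent, as in proline aldols onto aryl glyoxylates. With the keto ester held this way, the hand of the catalyst decides which ketone face reacts. The proline enantiomer that furnishes the 2S carbinol is the one used. The first run settles the choice.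
- Assumption for the enzymatic step: the dehydrogenase is the member of a commercial reductase panel that reduces the (3S)-formyl epimer of the precursor.
- No protecting groups are carried: all three phenols stay free, and the methyl ester is kept as the small leaving group for ring closure. The aldol product is taken into the enzymatic step without storage.

Step 1
Reactants: 1 syringaldehyde (4-hydroxy-3,5-dimethoxybenzaldehyde); 2 N-acetylglycine
Product: 4 (Z)-4-(4-acetoxy-3,5-dimethoxybenzylidene)-2-methyloxazol-5(4H)-one, via 2-methyloxazol-5(4H)-one 3 (not isolated)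
Conditions: Ac2O, NaOAc, 110 °C
Reagents that add atoms: acetic anhydride, CC(=O)OC(C)=O
Why: Erlenmeyer–Plöchl azlactone synthesis, in which acetic anhydride cyclodehydrates 2 to oxazolone 3, whose acidic ring CH2 condenses with the aldehyde in a Perkin-type step to the thermodynamically preferred Z-alkene, while the phenol is acetylated in the same pot and thereby shielded.

Step 2
Reactants: 4 (Z)-4-(4-acetoxy-3,5-dimethoxybenzylidene)-2-methyloxazol-5(4H)-one
Product: 6 3-(4-hydroxy-3,5-dimethoxyphenyl)-2-oxopropanoic acid, via (Z)-2-acetamido-3-(4-acetoxy-3,5-dimethoxyphenyl)acrylic acid 5 (not isolated)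
Conditions: acetone/H2O, reflux; then 3 M HCl, reflux, N2
Reagents that add atoms: water, O
Why: Stepwise azlactone hydrolysis, the classical route to arylpyruvic acids: water first opens the acyl–oxygen bond of the oxazolone to enamide acid 5, and hot dilute acid then hydrolyses the enamide to the α-keto acid (held largely as its conjugated enol) and cleaves the aryl acetate.

Step 3
Reactants: 6 3-(4-hydroxy-3,5-dimethoxyphenyl)-2-oxopropanoic acid
Product: 7 methyl 3-(4-hydroxy-3,5-dimethoxyphenyl)-2-oxopropanoate
Conditions: MeOH, H2SO4 (cat.), 40 °C, N2
Reagents that add atoms: methanol, CO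
Why: Fischer esterification of the carboxylic acid in excess methanol, which should leave the phenol untouched and, because the keto group sits mainly as its enol, should not ketalise the ketone.

Step 4
Reactants: 7 methyl 3-(4-hydroxy-3,5-dimethoxyphenyl)-2-oxopropanoate; 8 3-(4-hydroxy-3-methoxyphenyl)propanal
Product: 9 methyl (2S)-3-formyl-2-hydroxy-2-(4-hydroxy-3,5-dimethoxybenzyl)-4-(4-hydroxy-3-methoxyphenyl)butanoate (both epimers at C3)
Conditions: proline (30 mol%, whichever enantiomer leads to the 2S carbinol), DMF/H2O (20:1), 4 °C, slow addition of 8 to 7 (2 equiv)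
Reagents that add atoms: none
Why: Proline-catalysed enamine cross-aldol onto an activated ketone, in which the amine condenses preferentially with the unhindered aldehyde 8 and the enamine adds to the keto tautomer of 7, whose carbonyl is activated by the neighbouring ester and hydrogen-bonded to the catalyst carboxylic acid, so that the catalyst sets the carbinol face (2S) while the formyl-bearing carbon arises as an epimer mixture that is not relied on.

Step 5
Reactants: 9 methyl (2S)-3-formyl-2-hydroxy-2-(4-hydroxy-3,5-dimethoxybenzyl)-4-(4-hydroxy-3-methoxyphenyl)butanoate (both epimers at C3)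
Product: 11 (3S,4R)-3-hydroxy-3-(4-hydroxy-3,5-dimethoxybenzyl)-4-(4-hydroxy-3-methoxybenzyl)dihydrofuran-2(3H)-one, via methyl (2S,3R)-2,4-dihydroxy-2-(4-hydroxy-3,5-dimethoxybenzyl)-3-(4-hydroxy-3-methoxybenzyl)butanoate 10 (not isolated)
Conditions: alcohol dehydrogenase (panel hit), NADP+ (cat.), i-PrOH (5% v/v), KPi 0.1 M pH 8.0, DMSO (10% v/v), 30 °C, N2; then citric acid to pH 3
Reagents that add atoms: none
Why: The NADPH-dependent dehydrogenase should deliver hydride to the formyl carbon of the (2S,3S)-epimer of 9 only, while the (2S,3R)-epimer, whose C3–H is the sole acidic C–H because C2 carries no hydrogen, equilibrates through the phosphate-catalysed enol, so the whole mixture drains through one diastereomer. The closest known reaction type is the alcohol-dehydrogenase dynamic reductive kinetic resolution of α-branched aldehydes, joined here to the spontaneous lactonisation known from reductase reductions of γ-oxo esters. The lactone closes by 5-exo-trig acyl substitution: the primary hydroxyl of 10 adds to the methyl ester carbonyl and methanol leaves, which forms O1–C2 and removes the alcohol from the redox equilibrium. The new stereocentre C4 (R) is controlled by epimer recognition in the enzyme active site, and C3 (S) is carried unchanged from step 4. The step needs epimerisation to outrun both reduction of the slow epimer and retro-aldol cleavage or β-elimination; the substrate helps because the enolate would have to expel hydroxide, a poor leaving group, and the mild pH keeps the tertiary alkoxide concentration low. Chemoselectivity follows from the ester and the free phenols not being dehydrogenase substrates.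

Compound list
1 | syringaldehyde (4-hydroxy-3,5-dimethoxybenzaldehyde) | COc1cc(C=O)cc(OC)c1O | starting material
2 | N-acetylglycine | CC(=O)NCC(=O)O | starting material
3 | 2-methyloxazol-5(4H)-one | CC1=NCC(=O)O1 | intermediate (not isolated)
4 | (Z)-4-(4-acetoxy-3,5-dimethoxybenzylidene)-2-methyloxazol-5(4H)-one | CC(=O)Oc1c(OC)cc(/C=C2\N=C(C)OC2=O)cc1OC | intermediate
5 | (Z)-2-acetamido-3-(4-acetoxy-3,5-dimethoxyphenyl)acrylic acid | CC(=O)N/C(=C\c1cc(OC)c(OC(C)=O)c(OC)c1)C(=O)O | intermediate (not isolated)
6 | 3-(4-hydroxy-3,5-dimethoxyphenyl)-2-oxopropanoic acid (syringylpyruvic acid) | COc1cc(CC(=O)C(=O)O)cc(OC)c1O | intermediate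
7 | methyl 3-(4-hydroxy-3,5-dimethoxyphenyl)-2-oxopropanoate | COC(=O)C(=O)Cc1cc(OC)c(O)c(OC)c1 | intermediate
8 | 3-(4-hydroxy-3-methoxyphenyl)propanal | COc1cc(CCC=O)ccc1O | starting material
9 | methyl (2S)-3-formyl-2-hydroxy-2-(4-hydroxy-3,5-dimethoxybenzyl)-4-(4-hydroxy-3-methoxyphenyl)butanoate, both epimers at C3 | COc1cc(CC(C=O)[C@@](O)(Cc2cc(OC)c(O)c(OC)c2)C(=O)OC)ccc1O | intermediate
10 | methyl (2S,3R)-2,4-dihydroxy-2-(4-hydroxy-3,5-dimethoxybenzyl)-3-(4-hydroxy-3-methoxybenzyl)butanoate | COc1cc(C[C@H](CO)[C@@](O)(Cc2cc(OC)c(O)c(OC)c2)C(=O)OC)ccc1O | intermediate (not isolated)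
11 | (3S,4R)-3-hydroxy-3-(4-hydroxy-3,5-dimethoxybenzyl)-4-(4-hydroxy-3-methoxybenzyl)dihydrofuran-2(3H)-one | COc1cc(C[C@@H]2COC(=O)[C@]2(O)Cc2cc(OC)c(O)c(OC)c2)ccc1O | target

Total step count: 5
Longest linear sequence: 5 steps (1 → 4 → 6 → 7 → 9 → 11)

Steps most likely to fail

Step 5. Epimerisation at the formyl-bearing carbon may be too slow, since this C–H is activated only by the aldehyde and an inductive carbinol, so the reaction could stall as a simple kinetic resolution. Retro-aldol cleavage in the buffer could also erode the carbinol configuration, or no panel enzyme may accept the bulky aldehyde. The fallback replaces enzyme control by hydride reduction and separation; it sets out from 9 and comes back at 11. 9 is reduced with NaBH4 in MeOH at −40 °C, which should touch only the aldehyde, to give hydroxy ester 10 together with its C3 epimer, methyl (2S,3S)-2,4-dihydroxy-2-(4-hydroxy-3,5-dimethoxybenzyl)-3-(4-hydroxy-3-methoxybenzyl)butanoate F1. After an acetic acid quench, catalytic TsOH in CH2Cl2 should close both to lactones: 11 and its C4 epimer, (3S,4S)-3-hydroxy-3-(4-hydroxy-3,5-dimethoxybenzyl)-4-(4-hydroxy-3-methoxybenzyl)dihydrofuran-2(3H)-one F2. These are diastereomers and should separate on silica. The amount of 11 is then capped by the share of the (3S)-epimer in 9.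

Step 4. Facial selectivity at the ketone carbon may be poor, because the benzyl and ester arms offer the catalyst little contrast. Self-condensation of either partner may compete, and the keto ester rests mainly as its unreactive enol. The fallback uses resolution instead of asymmetric catalysis; it sets out from 7 and 8 and comes back at 11. The aldol is run with DL-proline under the same conditions to give the adduct as all four stereoisomers, methyl 3-formyl-2-hydroxy-2-(4-hydroxy-3,5-dimethoxybenzyl)-4-(4-hydroxy-3-methoxyphenyl)butanoate F3. Under the step 5 conditions the (2S) half should be funnelled to 11 via 10. The (2R) half either stays as aldehyde or is reduced at the same configuration of the formyl-bearing carbon to methyl (2R,3R)-2,4-dihydroxy-2-(4-hydroxy-3,5-dimethoxybenzyl)-3-(4-hydroxy-3-methoxybenzyl)butanoate F4, which closes to (3R,4R)-3-hydroxy-3-(4-hydroxy-3,5-dimethoxybenzyl)-4-(4-hydroxy-3-methoxybenzyl)dihydrofuran-2(3H)-one F5. Both outcomes differ from 11 constitutionally or as diastereomers and should be removable by chromatography. The enantiomer of 11 could arise only if the enzyme accepted the mirror-image aldehyde equally, which is not expected. Half of the material is given up.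

Step 3. The acid-catalysed esterification may over-react at the keto/enol carbon to a dimethyl ketal or methyl enol ether, and the electron-rich enol may be cleaved oxidatively on long exposure. The fallback is carboxylate alkylation instead of acyl substitution; it sets out from 6 and comes back at 7. Treatment with KHCO3 (1.1 equiv) and MeI in DMF at room temperature should methylate only the carboxylate in an SN2 step, because bicarbonate ionises the carboxylic acid but not the phenol or enol hydroxyls. This fallback makes no new compound (F0).

Further compounds
F1 | step 5 | methyl (2S,3S)-2,4-dihydroxy-2-(4-hydroxy-3,5-dimethoxybenzyl)-3-(4-hydroxy-3-methoxybenzyl)butanoate | COc1cc(C[C@@H](CO)[C@@](O)(Cc2cc(OC)c(O)c(OC)c2)C(=O)OC)ccc1O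
F2 | step 5 | (3S,4S)-3-hydroxy-3-(4-hydroxy-3,5-dimethoxybenzyl)-4-(4-hydroxy-3-methoxybenzyl)dihydrofuran-2(3H)-one | COc1cc(C[C@H]2COC(=O)[C@]2(O)Cc2cc(OC)c(O)c(OC)c2)ccc1O
F3 | step 4 | methyl 3-formyl-2-hydroxy-2-(4-hydroxy-3,5-dimethoxybenzyl)-4-(4-hydroxy-3-methoxyphenyl)butanoate, all four stereoisomers | COc1cc(CC(C=O)C(O)(Cc2cc(OC)c(O)c(OC)c2)C(=O)OC)ccc1O
F4 | step 4 | methyl (2R,3R)-2,4-dihydroxy-2-(4-hydroxy-3,5-dimethoxybenzyl)-3-(4-hydroxy-3-methoxybenzyl)butanoate | COc1cc(C[C@H](CO)[C@](O)(Cc2cc(OC)c(O)c(OC)c2)C(=O)OC)ccc1O
F5 | step 4 | (3R,4R)-3-hydroxy-3-(4-hydroxy-3,5-dimethoxybenzyl)-4-(4-hydroxy-3-methoxybenzyl)dihydrofuran-2(3H)-one | COc1cc(C[C@@H]2COC(=O)[C@@]2(O)Cc2cc(OC)c(O)c(OC)c2)ccc1O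
F0 | step 3 | none | none
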